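**Retrosynthetic overview** (carotenoid numbering; primed locants belong to the ε-end)
1. The C11=C12 bond is cut last (Wittig): C25 ε-end phosphonium salt 17 + C15 epoxy aldehyde 24; 17 is cut at C11'=C12' into the C15 ε-end phosphonium salt 13 and the C10 dialdehyde 14.
2. Epoxide end: the trimethylcyclohexene ring is bought as β-cyclocitral; the oxirane (5R,6S) is closed by Sharpless epoxidation of β-cyclogeraniol, and C8–C11 are added by Horner–Wadsworth–Emmons olefination.
3. ε-End: the cyclohexene C1'–C6' is the only carbocycle that is built. A catalytic enantioselective Diels–Alder reaction of methacrolein with the terminal diene of the acyclic C11 tetraenyl silyl ether 7 makes C2'–C3' and C1'–C6' together, sets C6' and delivers the whole C15 end group; the formyl group then becomes the second methyl group on C1'.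
4. Feature that allows it: in the ε-ring the C4'=C5' double bond lies opposite the C1'–C2' edge (cyclohexene retron); C6' bears the C7'=C8' alkene, which in 7 is conjugated with the diene C3'=C4'–C5'=C6' and steers the regiochemistry; C1' is a gem-dimethyl quaternary carbon, so one methyl can enter as the activating CHO group of the dienophile.
5. Ring order: ε-cyclohexene (step 6, fragment 1), then oxirane (step 14, fragment 2); the fragments meet in step 18.

Key step: step 6

Assumption: the sense of induction in step 6 is taken from the accepted pre-transition-state model for 2-substituted acroleins on this catalyst class (formyl C–H···O contact, s-trans enal, attack anti to the shielding phenyl group); should the sense be found opposite, the enantiomeric catalyst is used and nothing else changes. Compounds 1, 4, 8, 14, 18 and 22 are taken as commercial (4 and 22 as E/Z mixtures, drawn E).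

**Fragment 1 (ε-end)**

Step 1
Reactants: 1 (E)-3-methylpent-2-en-4-yn-1-ol
Product: 2 (E)-3-methylpenta-2,4-dien-1-ol
Conditions: H2 (1 atm, 1 equiv taken up), Pd/CaCO3 poisoned with Pb(OAc)2, quinoline, EtOAc–hexane, 0 °C to rt
Reagents that add atoms: none
Why: Lindlar-type semihydrogenation of the terminal alkyne stops at the vinyl group and leaves the (E)-trisubstituted alkene, which later places the diene substituent on the outside of the s-cis diene, untouched.

Step 2
Reactants: 2 (E)-3-methylpenta-2,4-dien-1-ol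
Product: 3 (E)-3-methylpenta-2,4-dienal
Conditions: activated MnO2 (excess), CH2Cl2, rt; used at once as a solution
Reagents that add atoms: none
Why: MnO2 oxidises the allylic alcohol selectively and without E/Z isomerisation, and the volatile dienal is not stored.

Step 3
Reactants: 3 (E)-3-methylpenta-2,4-dienal; 4 ethyl (E)-4-(diethoxyphosphoryl)-3-methylbut-2-enoate
Product: 5 ethyl (2E,4E,6E)-3,7-dimethylnona-2,4,6,8-tetraenoate
Conditions: 4, NaH, THF, 0 °C; then 3, 0 °C to rt; chromatography
Reagents that add atoms: none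
Why: Horner–Wadsworth–Emmons olefination with the vinylogous phosphonate should form the new C7'=C8' bond E-selectively, and the minor (2Z) isomer is removed by chromatography.

Step 4
Reactants: 5 ethyl (2E,4E,6E)-3,7-dimethylnona-2,4,6,8-tetraenoate
Product: 6 (2E,4E,6E)-3,7-dimethylnona-2,4,6,8-tetraen-1-ol
Conditions: (i-Bu)2AlH (2.2 equiv), CH2Cl2, −78 °C; aqueous KNaC4H4O6
Reagents that add atoms: none
Why: (i-Bu)2AlH reduces the conjugated ester by 1,2-addition to the allylic alcohol without touching the polyene.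

Step 5
Reactants: 6 (2E,4E,6E)-3,7-dimethylnona-2,4,6,8-tetraen-1-ol
Product: 7 tert-butyl{[(2E,4E,6E)-3,7-dimethylnona-2,4,6,8-tetraen-1-yl]oxy}dimethylsilane
Conditions: TBSCl, imidazole, CH2Cl2, 0 °C
Reagents that add atoms: tert-butyldimethylsilyl chloride, CC(C)(C)[Si](C)(C)Cl
Why: Silylation masks the hydroxyl group, which would bind the boron catalyst, and puts a bulky group next to the far terminus of the internal diene.

Step 6
Reactants: 7 tert-butyl{[(2E,4E,6E)-3,7-dimethylnona-2,4,6,8-tetraen-1-yl]oxy}dimethylsilane; 8 methacrolein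
Product: 9 (1R,2S)-2-[(1E,3E)-5-{[tert-butyl(dimethyl)silyl]oxy}-3-methylpenta-1,3-dien-1-yl]-1,3-dimethylcyclohex-3-ene-1-carbaldehyde (formyl group cis to the side chain)
Conditions: 8 (3 equiv), (R)-1-(2-methylphenyl)-3,3-diphenyltetrahydro-1H,3H-pyrrolo[1,2-c][1,3,2]oxazaborole (C24H24BNO, 20 mol %) protonated with (CF3SO2)2NH (17 mol %), CH2Cl2, −78 °C; chromatography
Reagents that add atoms: none
Why: The oxazaborolidinium cation binds methacrolein at boron and lowers its LUMO, so the terminal s-cis diene of 7 adds in a concerted but strongly asynchronous [4π+2π] cycloaddition: the CH2 terminus (C3') bonds first to the β-carbon of the enal and the alkenyl-bearing terminus (C6') then closes onto the α-carbon (C1'). The closest known reaction type is the chiral oxazaborolidine-catalysed Diels–Alder reaction of 2-substituted acroleins with 1-alkenyl-2-methyl-1,3-dienes, which gives the same vicinal tertiary/quaternary carbon pair. The cyclohexene closes intermolecularly in the suprafacial–suprafacial mode, with the new ring double bond appearing at C4'=C5'. C6' is set by catalyst control of the enal face (the (R)-catalyst should expose the face of the α-carbon that gives the 1R centre) combined with the endo orientation of the formyl group, which is favoured because the exo alternative pushes the α-methyl group against the C5' methyl group of the diene; the quaternary C1' centre is set in the same event and is erased in step 8. Regiochemistry follows from the conjugated C7'=C8'–C9'=C10' substituent, which puts the largest HOMO coefficient on the terminal CH2 and lets the developing positive charge spread over a heptatrienyl unit; site selectivity rests on the unsubstituted terminus of the terminal diene, both termini of the internal diene being substituted and one flanked by the silyloxymethyl group. Any exo adduct, which would lead to the enantiomeric ring after step 8, is a diastereomer and is removed by chromatography here.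

Step 7
Reactants: 9 (1R,2S)-2-[(1E,3E)-5-{[tert-butyl(dimethyl)silyl]oxy}-3-methylpenta-1,3-dien-1-yl]-1,3-dimethylcyclohex-3-ene-1-carbaldehyde
Product: 10 N'-[(E)-{(1R,2S)-2-[(1E,3E)-5-{[tert-butyl(dimethyl)silyl]oxy}-3-methylpenta-1,3-dien-1-yl]-1,3-dimethylcyclohex-3-en-1-yl}methylidene]-4-methylbenzenesulfonohydrazide
Conditions: TsNHNH2 (1.1 equiv), EtOH, rt
Reagents that add atoms: p-toluenesulfonyl hydrazide, Cc1ccc(cc1)S(=O)(=O)NN
Why: Condensation of the aldehyde with tosylhydrazide is mild and neutral, and the quaternary α-carbon excludes enolisation or epimerisation.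

Step 8
Reactants: 10 the tosylhydrazone of 9
Product: 11 tert-butyldimethyl{[(2E,4E)-3-methyl-5-[(1R)-2,6,6-trimethylcyclohex-2-en-1-yl]penta-2,4-dien-1-yl]oxy}silane
Conditions: catecholborane (C6H4O2BH, 2 equiv), CHCl3, 0 °C to rt; then NaOAc·3H2O, reflux
Reagents that add atoms: none
Why: Caglioti-type reduction (hydride to the C=N carbon, loss of sulfinate, then of N2 from the diazene) turns CH=N into CH3 under non-basic conditions that spare the doubly allylic C6'–H, the alkenes and the silyl ether; the temporary quaternary stereocentre becomes the gem-dimethyl carbon C1' and C6' is now (R).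

Step 9
Reactants: 11 tert-butyldimethyl{[(2E,4E)-3-methyl-5-[(1R)-2,6,6-trimethylcyclohex-2-en-1-yl]penta-2,4-dien-1-yl]oxy}silane
Product: 13 [(2E,4E)-3-methyl-5-[(1R)-2,6,6-trimethylcyclohex-2-en-1-yl]penta-2,4-dien-1-yl]triphenylphosphonium bromide, via C15 dienol 12 (not isolated)
Conditions: PPh3·HBr (1.1 equiv), MeOH, rt; crystallisation
Reagents that add atoms: triphenylphosphine hydrobromide, Br.c1ccc(cc1)P(c1ccccc1)c1ccccc1
Why: Acidic methanolysis frees the primary allylic alcohol, which ionises to the dienyl cation and is captured by PPh3 at the terminal carbon (standard salt formation for C15 end groups); crystallisation should remove any Z salt.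

Step 10
Reactants: 13 the C15 phosphonium bromide; 14 (2E,4E,6E)-2,7-dimethylocta-2,4,6-trienedial
Product: 15 (2E,4E,6E,8E,10E,12E)-2,7,11-trimethyl-13-[(1R)-2,6,6-trimethylcyclohex-2-en-1-yl]trideca-2,4,6,8,10,12-hexaenal
Conditions: 14 (2.5 equiv), NaOMe, CH2Cl2–MeOH, 0 °C to rt; then n-heptane, reflux, dark
Reagents that add atoms: none
Why: Wittig olefination of the semi-stabilised ylide with an excess of the symmetrical dialdehyde should stop at mono-condensation (C11'=C12'), and heating equilibrates the new double bond to E.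

Step 11
Reactants: 15 the C25 hexaenal
Product: 16 (2E,4E,6E,8E,10E,12E)-2,7,11-trimethyl-13-[(1R)-2,6,6-trimethylcyclohex-2-en-1-yl]trideca-2,4,6,8,10,12-hexaen-1-ol
Conditions: NaBH4, EtOH–THF, 0 °C
Reagents that add atoms: none
Why: Borohydride reduces the conjugated aldehyde by 1,2-addition and leaves the polyene and C6' untouched.

Step 12
Reactants: 16 the C25 hexaenol
Product: 17 [(2E,4E,6E,8E,10E,12E)-2,7,11-trimethyl-13-[(1R)-2,6,6-trimethylcyclohex-2-en-1-yl]trideca-2,4,6,8,10,12-hexaen-1-yl]triphenylphosphonium bromide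
Conditions: PPh3·HBr (1.05 equiv), CH2Cl2–MeOH, 0 °C to rt, dark
Reagents that add atoms: triphenylphosphine hydrobromide, Br.c1ccc(cc1)P(c1ccccc1)c1ccccc1
Why: The polyenylic alcohol ionises readily and PPh3 should trap the cation at the terminal carbon (C12), which keeps the full conjugation, as in the usual preparation of polyenyl Wittig salts.

**Fragment 2 (epoxide end)**

Step 13
Reactants: 18 β-cyclocitral (2,6,6-trimethylcyclohex-1-ene-1-carbaldehyde)
Product: 19 β-cyclogeraniol [(2,6,6-trimethylcyclohex-1-en-1-yl)methanol]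
Conditions: NaBH4, MeOH, 0 °C
Reagents that add atoms: none
Why: Simple 1,2-reduction of the hindered enal gives the allylic alcohol needed to direct the epoxidation.

Step 14
Reactants: 19 β-cyclogeraniol
Product: 20 [(1R,6R)-2,2,6-trimethyl-7-oxabicyclo[4.1.0]heptan-1-yl]methanol
Conditions: Ti(Oi-Pr)4 (20 mol %), diethyl D-(−)-tartrate [(2S,3S), 24 mol %], t-BuOOH, 4 Å molecular sieves, CH2Cl2, −20 °C
Reagents that add atoms: tert-butyl hydroperoxide, CC(C)(C)OO
Why: Sharpless asymmetric epoxidation of the tetrasubstituted allylic alcohol delivers oxygen syn to one alkene face chosen by the titanium tartrate (the D-tartrate face corresponds to 5R,6S of the target), so both oxirane stereocentres are set in one event.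

Step 15
Reactants: 20 the epoxy alcohol
Product: 21 (1S,6R)-2,2,6-trimethyl-7-oxabicyclo[4.1.0]heptane-1-carbaldehyde
Conditions: (n-Pr)4N[RuO4] (5 mol %), N-methylmorpholine N-oxide, 4 Å molecular sieves, CH2Cl2, rt
Reagents that add atoms: none
Why: Ley–Griffith oxidation is neutral, so the acid-labile tetrasubstituted epoxide survives, and the aldehyde has no α-hydrogen to epimerise.

Step 16
Reactants: 21 the epoxy aldehyde; 22 diethyl [(E)-3-cyano-2-methylprop-2-en-1-yl]phosphonate
Product: 23 (2E,4E)-3-methyl-5-[(1S,6R)-2,2,6-trimethyl-7-oxabicyclo[4.1.0]heptan-1-yl]penta-2,4-dienenitrile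
Conditions: 22, NaH, THF, 0 °C; then 21, 0 °C to rt; chromatography
Reagents that add atoms: none
Why: Horner–Wadsworth–Emmons olefination should give the E-configured C7=C8 bond under basic conditions that leave the epoxide alone; the minor (2Z) isomer is removed by chromatography.

Step 17
Reactants: 23 the epoxy dienenitrile
Product: 24 (2E,4E)-3-methyl-5-[(1S,6R)-2,2,6-trimethyl-7-oxabicyclo[4.1.0]heptan-1-yl]penta-2,4-dienal
Conditions: (i-Bu)2AlH (1.2 equiv), toluene, −78 °C; then wet SiO2 or aqueous KNaC4H4O6, 0 °C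
Reagents that add atoms: water, O
Why: Partial reduction of the nitrile to the aluminium imide and near-neutral hydrolysis gives the enal directly without exposing the vinyl epoxide to acid.

**Union**

Step 18
Reactants: 17 the C25 phosphonium bromide; 24 the C15 epoxy aldehyde
Product: 25 (5R,6S,6'R)-5,6-epoxy-5,6-dihydro-β,ε-carotene (target)
Conditions: NaOMe, CH2Cl2–MeOH, 0 °C to rt; then EtOH–heptane, reflux under Ar in the dark; crystallisation
Reagents that add atoms: none
Why: Wittig olefination of the polyenyl ylide with the enal forms C11=C12 under purely basic conditions, which protect the 5,6-epoxide from rearrangement to the 5,8-furanoid oxide; heating equilibrates a Z bond at C11=C12 to all-E and none of the three stereocentres is touched.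

**Compound list**
1 | (E)-3-methylpent-2-en-4-yn-1-ol | C#C/C(C)=C/CO | starting material
2 | (E)-3-methylpenta-2,4-dien-1-ol | C=C/C(C)=C/CO | intermediate
3 | (E)-3-methylpenta-2,4-dienal | C=C/C(C)=C/C=O | intermediate
4 | ethyl (E)-4-(diethoxyphosphoryl)-3-methylbut-2-enoate | CCOC(=O)/C=C(\C)CP(=O)(OCC)OCC | starting material
5 | ethyl (2E,4E,6E)-3,7-dimethylnona-2,4,6,8-tetraenoate | C=C/C(C)=C/C=C/C(C)=C/C(=O)OCC | intermediate
6 | (2E,4E,6E)-3,7-dimethylnona-2,4,6,8-tetraen-1-ol | C=C/C(C)=C/C=C/C(C)=C/CO | intermediate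
7 | tert-butyl{[(2E,4E,6E)-3,7-dimethylnona-2,4,6,8-tetraen-1-yl]oxy}dimethylsilane | C=C/C(C)=C/C=C/C(C)=C/CO[Si](C)(C)C(C)(C)C | intermediate
8 | methacrolein (2-methylprop-2-enal) | CC(=C)C=O | starting material
9 | (1R,2S)-2-[(1E,3E)-5-{[tert-butyl(dimethyl)silyl]oxy}-3-methylpenta-1,3-dien-1-yl]-1,3-dimethylcyclohex-3-ene-1-carbaldehyde | CC1=CCC[C@@](C)(C=O)[C@H]1/C=C/C(C)=C/CO[Si](C)(C)C(C)(C)C | intermediate
10 | (E)-tosylhydrazone of 9 | CC1=CCC[C@@](C)(/C=N/NS(=O)(=O)c2ccc(C)cc2)[C@H]1/C=C/C(C)=C/CO[Si](C)(C)C(C)(C)C | intermediate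
11 | tert-butyldimethyl{[(2E,4E)-3-methyl-5-[(1R)-2,6,6-trimethylcyclohex-2-en-1-yl]penta-2,4-dien-1-yl]oxy}silane | CC1=CCCC(C)(C)[C@H]1/C=C/C(C)=C/CO[Si](C)(C)C(C)(C)C | intermediate
12 | (2E,4E)-3-methyl-5-[(1R)-2,6,6-trimethylcyclohex-2-en-1-yl]penta-2,4-dien-1-ol | CC1=CCCC(C)(C)[C@H]1/C=C/C(C)=C/CO | intermediate
13 | [(2E,4E)-3-methyl-5-[(1R)-2,6,6-trimethylcyclohex-2-en-1-yl]penta-2,4-dien-1-yl]triphenylphosphonium bromide | CC1=CCCC(C)(C)[C@H]1/C=C/C(C)=C/C[P+](c2ccccc2)(c3ccccc3)c4ccccc4.[Br-] | intermediate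
14 | (2E,4E,6E)-2,7-dimethylocta-2,4,6-trienedial | O=C/C(C)=C/C=C/C=C(C)/C=O | starting material
15 | (2E,4E,6E,8E,10E,12E)-2,7,11-trimethyl-13-[(1R)-2,6,6-trimethylcyclohex-2-en-1-yl]trideca-2,4,6,8,10,12-hexaenal | CC1=CCCC(C)(C)[C@H]1/C=C/C(C)=C/C=C/C(C)=C/C=C/C=C(C)/C=O | intermediate
16 | (2E,4E,6E,8E,10E,12E)-2,7,11-trimethyl-13-[(1R)-2,6,6-trimethylcyclohex-2-en-1-yl]trideca-2,4,6,8,10,12-hexaen-1-ol | CC1=CCCC(C)(C)[C@H]1/C=C/C(C)=C/C=C/C(C)=C/C=C/C=C(C)/CO | intermediate
17 | [(2E,4E,6E,8E,10E,12E)-2,7,11-trimethyl-13-[(1R)-2,6,6-trimethylcyclohex-2-en-1-yl]trideca-2,4,6,8,10,12-hexaen-1-yl]triphenylphosphonium bromide | CC1=CCCC(C)(C)[C@H]1/C=C/C(C)=C/C=C/C(C)=C/C=C/C=C(C)/C[P+](c2ccccc2)(c3ccccc3)c4ccccc4.[Br-] | intermediate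
18 | β-cyclocitral | CC1=C(C=O)C(C)(C)CCC1 | starting material
19 | β-cyclogeraniol | CC1=C(CO)C(C)(C)CCC1 | intermediate
20 | [(1R,6R)-2,2,6-trimethyl-7-oxabicyclo[4.1.0]heptan-1-yl]methanol | OC[C@@]12O[C@]1(C)CCCC2(C)C | intermediate
21 | (1S,6R)-2,2,6-trimethyl-7-oxabicyclo[4.1.0]heptane-1-carbaldehyde | O=C[C@@]12O[C@]1(C)CCCC2(C)C | intermediate
22 | diethyl [(E)-3-cyano-2-methylprop-2-en-1-yl]phosphonate | CCOP(=O)(OCC)C/C(C)=C/C#N | starting material
23 | (2E,4E)-3-methyl-5-[(1S,6R)-2,2,6-trimethyl-7-oxabicyclo[4.1.0]heptan-1-yl]penta-2,4-dienenitrile | N#C/C=C(C)/C=C/[C@@]12O[C@]1(C)CCCC2(C)C | intermediate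
24 | (2E,4E)-3-methyl-5-[(1S,6R)-2,2,6-trimethyl-7-oxabicyclo[4.1.0]heptan-1-yl]penta-2,4-dienal | O=C/C=C(C)/C=C/[C@@]12O[C@]1(C)CCCC2(C)C | intermediate
25 | (5R,6S,6'R)-5,6-epoxy-5,6-dihydro-β,ε-carotene | CC1=CCCC(C)(C)[C@H]1/C=C/C(C)=C/C=C/C(C)=C/C=C/C=C(C)/C=C/C=C(C)/C=C/[C@@]12O[C@]1(C)CCCC2(C)C | target

**Totals**
Total step count: 18.
Longest linear sequence: 13 steps (steps 1–12, then step 18).

**Steps most likely to fail**

Step 6. What may go wrong: competing cycloaddition at the internal C7'–C10' diene, acid-induced ionisation or oligomerisation of the electron-rich tetraenyl silyl ether, and an incomplete endo preference that lowers the enantiomeric purity at C6'. Fallback: the cycloaddition is moved to the ester oxidation level, where the internal diene is a deactivated dienoate and no ionisable allylic C–O bond is present. It sets out from 5, which is treated with 8 and the same oxazaborolidinium catalyst (CH2Cl2, −78 to −40 °C) to give ethyl (2E,4E)-5-[(1S,6R)-6-formyl-2,6-dimethylcyclohex-2-en-1-yl]-3-methylpenta-2,4-dienoate F1. Condensation with TsNHNH2 gives its (E)-tosylhydrazone F2, and reduction with catecholborane then NaOAc·3H2O gives ethyl (2E,4E)-3-methyl-5-[(1R)-2,6,6-trimethylcyclohex-2-en-1-yl]penta-2,4-dienoate F3. Reduction with (i-Bu)2AlH comes back to the route at 12, which is converted into 13 with PPh3·HBr as in step 9.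

Step 8. What may go wrong: slow hydride delivery to the neopentyl-type C=N carbon and competing hydroboration of the side-chain diene. Fallback: a stepwise deoxygenation through the alcohol. It sets out from 9, which NaBH4 (MeOH, 0 °C) reduces to [(1R,2S)-2-[(1E,3E)-5-{[tert-butyl(dimethyl)silyl]oxy}-3-methylpenta-1,3-dien-1-yl]-1,3-dimethylcyclohex-3-en-1-yl]methanol F4. MsCl and Et3N give the methanesulfonate of that alcohol F5, and displacement with LiEt3BH (THF, reflux) comes back to the route at 11.

Step 12. What may go wrong: capture of the hexaenyl cation at an internal position, E/Z scrambling, and migration of the ε-ring double bond under the acidic salt-forming conditions. Fallback: the polarity of the last olefination is reversed, so that the C25 unit stays an aldehyde and steps 11 and 12 are not needed. It sets out from 24, which NaBH4 reduces to (2E,4E)-3-methyl-5-[(1S,6R)-2,2,6-trimethyl-7-oxabicyclo[4.1.0]heptan-1-yl]penta-2,4-dien-1-ol F6. An Appel reaction (CBr4, PPh3, 2,6-lutidine, CH2Cl2, −20 °C) gives (1S,6R)-1-[(1E,3E)-5-bromo-3-methylpenta-1,3-dien-1-yl]-2,2,6-trimethyl-7-oxabicyclo[4.1.0]heptane F7, and PPh3 in EtOAc gives [(2E,4E)-3-methyl-5-[(1S,6R)-2,2,6-trimethyl-7-oxabicyclo[4.1.0]heptan-1-yl]penta-2,4-dien-1-yl]triphenylphosphonium bromide F8, made without acid. Wittig olefination of F8 with 15 (NaOMe, CH2Cl2–MeOH) and thermal equilibration comes back to the route at 25.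

**Further compounds**
F1 | step 6 | ethyl (2E,4E)-5-[(1S,6R)-6-formyl-2,6-dimethylcyclohex-2-en-1-yl]-3-methylpenta-2,4-dienoate | CC1=CCC[C@@](C)(C=O)[C@H]1/C=C/C(C)=C/C(=O)OCC
F2 | step 6 | (E)-tosylhydrazone of F1 | CC1=CCC[C@@](C)(/C=N/NS(=O)(=O)c2ccc(C)cc2)[C@H]1/C=C/C(C)=C/C(=O)OCC
F3 | step 6 | ethyl (2E,4E)-3-methyl-5-[(1R)-2,6,6-trimethylcyclohex-2-en-1-yl]penta-2,4-dienoate | CC1=CCCC(C)(C)[C@H]1/C=C/C(C)=C/C(=O)OCC
F4 | step 8 | [(1R,2S)-2-[(1E,3E)-5-{[tert-butyl(dimethyl)silyl]oxy}-3-methylpenta-1,3-dien-1-yl]-1,3-dimethylcyclohex-3-en-1-yl]methanol | CC1=CCC[C@@](C)(CO)[C@H]1/C=C/C(C)=C/CO[Si](C)(C)C(C)(C)C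
F5 | step 8 | methanesulfonate of F4 | CC1=CCC[C@@](C)(COS(C)(=O)=O)[C@H]1/C=C/C(C)=C/CO[Si](C)(C)C(C)(C)C
F6 | step 12 | (2E,4E)-3-methyl-5-[(1S,6R)-2,2,6-trimethyl-7-oxabicyclo[4.1.0]heptan-1-yl]penta-2,4-dien-1-ol | OC/C=C(C)/C=C/[C@@]12O[C@]1(C)CCCC2(C)C
F7 | step 12 | (1S,6R)-1-[(1E,3E)-5-bromo-3-methylpenta-1,3-dien-1-yl]-2,2,6-trimethyl-7-oxabicyclo[4.1.0]heptane | BrC/C=C(C)/C=C/[C@@]12O[C@]1(C)CCCC2(C)C
F8 | step 12 | [(2E,4E)-3-methyl-5-[(1S,6R)-2,2,6-trimethyl-7-oxabicyclo[4.1.0]heptan-1-yl]penta-2,4-dien-1-yl]triphenylphosphonium bromide | C(/C=C(C)/C=C/[C@@]12O[C@]1(C)CCCC2(C)C)[P+](c3ccccc3)(c4ccccc4)c5ccccc5.[Br-]
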